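**Strategy.** Daucane locants are used (C1: methyl-bearing ring-fusion carbon; C8: methyl-bearing oxirane carbon; C9: oxirane CH; C10: ring CH2). The seven-membered ring is read as a cyclopentane (C1, C5, C6, C7, C8) enlarged by C9–C10, with the oxirane oxygen as a former cyclopentanol oxygen on C8. In one operation an alkoxy radical of an epoxy cis-bicyclo[3.3.0]octan-2-ol cleaves C1–C8, the tertiary C1 radical adds to a vinylsulfonium salt (C1–C10), and the resulting sulfur ylide attacks the unveiled C8 ketone (C8–C9) and closes the oxirane. The cycloheptane and the epoxide form together; the precursor's C1 and C8 configurations are erased.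

Key step: step 11

Remark on locants: the daucane numbering of the target is kept for every intermediate (C2, C3: five-ring CH2; C4: carbinol carbon with isopropyl; C5: ring-fusion CH; C6: CH–O-aroyl; C7: CH–OH); β is the face of the C4 hydroxyl, α the opposite face.

Assumption: the diacetate obtained from cycloocta-1,5-diene is taken as the endo,endo isomer; these two carbinol centres are removed by oxidation in step 4, so the assumption does not affect the later route.

Step 1
Reactants: 1 (1Z,5Z)-cycloocta-1,5-diene
Product: 2 rac-endo,endo-cis-bicyclo[3.3.0]octane-2,6-diyl diacetate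
Conditions: Pd(OAc)2 (cat.), Pb(OAc)4, AcOH, rt
Reagents that add atoms: lead tetraacetate, CC(=O)O[Pb](OC(C)=O)(OC(C)=O)OC(C)=O
Why: Palladium-catalysed transannular oxidative diacetoxylation, in which acetoxypalladation of one alkene, insertion of the second alkene across the ring and oxidative C–O bond formation give the 2,6-difunctionalised bicycle, the cis ring fusion being imposed by the transannular syn insertion.

Step 2
Reactants: 2 rac-endo,endo-cis-bicyclo[3.3.0]octane-2,6-diyl diacetate
Product: 3 rac-endo,endo-cis-bicyclo[3.3.0]octane-2,6-diol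
Conditions: K2CO3, MeOH, rt
Reagents that add atoms: none
Why: Base-catalysed methanolysis (transesterification) of both acetates, which touches no stereocentre.

Step 3
Reactants: 3 rac-endo,endo-cis-bicyclo[3.3.0]octane-2,6-diol
Product: 4 (1R,2S,5R,6S)-cis-bicyclo[3.3.0]octane-2,6-diol
Conditions: lipase from Burkholderia cepacia, vinyl acetate, t-BuOMe, 30 °C, run to just beyond half conversion, chromatographic separation
Reagents that add atoms: none
Why: Lipase-catalysed kinetic resolution by acylation, in which the enzyme should follow the empirical rule for secondary alcohols and acetylate the (R)-carbinols of the (1S,2R,5S,6R) enantiomer, leaving the required (1R,2S,5R,6S)-diol.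

Step 4
Reactants: 4 (1R,2S,5R,6S)-cis-bicyclo[3.3.0]octane-2,6-diol
Product: 5 (1R,5R)-cis-bicyclo[3.3.0]octane-2,6-dione
Conditions: TEMPO (cat.), KBr (cat.), NaOCl, NaHCO3, CH2Cl2/H2O, 0 °C
Reagents that add atoms: none
Why: Anelli oxidation of both secondary alcohols; the ring-fusion centres α to the carbonyls cannot epimerise singly because the trans-fused bicycle is prohibitively strained.

Step 5
Reactants: 5 (1R,5R)-cis-bicyclo[3.3.0]octane-2,6-dione
Product: 6 (1R,5R,6R)-6-hydroxy-6-isopropyl-cis-bicyclo[3.3.0]octan-2-one
Conditions: iPrMgCl (1.05 equiv), CeCl3, THF, −78 °C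
Reagents that add atoms: isopropylmagnesium chloride, CC(C)[Mg]Cl
Why: Organocerium 1,2-addition (enolisation suppressed); the two carbonyls are homotopic through the C2 axis, so mono-addition gives one constitution, and attack from the convex face sets C4 with isopropyl α and hydroxyl β.

Step 6
Reactants: 6 (1R,5R,6R)-6-hydroxy-6-isopropyl-cis-bicyclo[3.3.0]octan-2-one
Product: 7 C7=C8 trimethylsilyl enol ether of 6 carrying the 4β-trimethylsilyl ether
Conditions: LiN(iPr)2 (2.3 equiv), Me3SiCl (3 equiv), THF, −78 to 0 °C
Reagents that add atoms: chlorotrimethylsilane, C[Si](C)(C)Cl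
Why: Kinetic enolisation with in situ silyl trapping should give the less substituted C7–C8 silyl enol ether rather than the strained ring-fusion isomer, and the C4 alkoxide is silylated in the same operation.

Step 7
Reactants: 7 C7=C8 trimethylsilyl enol ether of 6 carrying the 4β-trimethylsilyl ether
Product: 8 diquinane enone (C8 ketone, C6=C7 alkene, 4β-OSiMe3)
Conditions: Pd(OAc)2 (10 mol %), O2 (1 atm), DMSO, rt
Reagents that add atoms: none
Why: Saegusa–Ito oxidation, in which the palladium enolate at C7 undergoes syn β-hydride elimination of H6 to give the cyclopentenone while the tertiary silyl ether is inert.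

Step 8
Reactants: 8 diquinane enone (C8 ketone, C6=C7 alkene, 4β-OSiMe3)
Product: 9 1-methyl diquinane enone (angular methyl on C1, α face)
Conditions: LiN(iPr)2, THF, −78 °C; MeI, DMPU, −78 to −30 °C
Reagents that add atoms: iodomethane, CI
Why: Kinetic α′-deprotonation of the enone at C1, its only α′ position, gives the cross-conjugated enolate whose C-methylation creates the quaternary centre; the methyl must enter on the convex α face because only the cis-fused bicycle is accessible.

Step 9
Reactants: 9 1-methyl diquinane enone (angular methyl on C1, α face)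
Product: 10 tertiary allylic alcohol (8β-OH, 8α-CH3)
Conditions: MeLi, CeCl3, THF, −78 °C
Reagents that add atoms: methyllithium, [Li]C
Why: Organocerium 1,2-addition to the hindered enone carbonyl, expected from the convex face because ring A shields the concave face, gives the 8β-alcohol; this centre only has to direct step 10 and becomes sp2 again in step 11.

Step 10
Reactants: 10 tertiary allylic alcohol (8β-OH, 8α-CH3)
Product: 11 epoxy diquinanol (6β,7β-oxirane, 8β-OH)
Conditions: VO(acac)2 (5 mol %), t-BuOOH, CH2Cl2, 0 °C
Reagents that add atoms: tert-butyl hydroperoxide, CC(C)(C)OO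
Why: Hydroxyl-directed vanadium-catalysed epoxidation of the cyclic allylic alcohol delivers oxygen syn to the 8β-OH and so places the 6,7-oxirane on the concave β face, which an undirected peracid would not reach.

Step 11
Reactants: 11 epoxy diquinanol (6β,7β-oxirane, 8β-OH); 12 diphenyl(vinyl)sulfonium trifluoromethanesulfonate
Product: 15 6β,7β:8α,9α-diepoxy-4β-(trimethylsilyloxy)daucane, via keto sulfonium triflate 13 (not isolated), via sulfonium ylide 14 (not isolated)
Conditions: [Ir(dF(CF3)ppy)2(5,5'-d(CF3)bpy)]PF6 (2 mol %), Bu4P+ (MeO)2PO2− (25 mol %), 12 (2 equiv), CH2Cl2, blue LEDs, rt; then DBU, 0 °C to rt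
Reagents that add atoms: none
Why: Proposed new method: photoinduced proton-coupled electron transfer (excited iridium photocatalyst, phosphate base) converts the free C8 hydroxyl into an alkoxy radical whose β-scission cleaves C1–C8 to the tertiary C1 radical and the C8 methyl ketone, the radical adds to the CH2 terminus of 12 (C1–C10), the α-sulfonium radical is reduced by the reduced photocatalyst to ylide 14 (buffered as salt 13 and released again by DBU), and 14 adds to the C8 carbonyl (C8–C9) before the alkoxide displaces Ph2S (C9–O). The closest known reaction types are photocatalytic alkoxy-radical ring-opening Giese reactions of cycloalkanols, radical addition to vinylsulfonium salts with reduction to the ylide, and the vinylsulfonium epoxy-annulation (conjugate addition then intramolecular Corey–Chaykovsky epoxidation); their merger into a two-carbon ring expansion is what is new. The cycloheptane closes by 7-exo-trig attack of the ylide carbon on the ketone and the oxirane by 3-exo-tet displacement of the sulfide. C1 is set by approach of 12 to the planar radical anti to the C5 side chain (C10 α, methyl β, hence the trans ring fusion) whatever the C1 and C8 configurations of 11, C8 by carbonyl addition in the rotamer that keeps the ketone oxygen anti to the adjacent 6,7-oxirane oxygen (8-O α), and C9 by the cis fusion that an oxirane on a seven-membered ring requires. The step needs O–H activation only at C8 (the C4 oxygen is silylated), scission of C1–C8 rather than C7–C8 (the latter would give a disfavoured oxiranyl radical) and carbonyl addition rather than proton transfer by the ylide (the ylide is too weakly basic to enolise the methyl ketone).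

Step 12
Reactants: 15 6β,7β:8α,9α-diepoxy-4β-(trimethylsilyloxy)daucane
Product: 16 6β,7β:8α,9α-diepoxydaucan-4β-ol
Conditions: Bu4NF, THF, 0 °C
Reagents that add atoms: none
Why: Fluoride-induced desilylation of the tertiary trimethylsilyl ether, under which both oxiranes are inert.

Step 13
Reactants: 16 6β,7β:8α,9α-diepoxydaucan-4β-ol; 17 4-hydroxybenzoic acid
Product: 18 8α,9α-epoxy-4β,7β-dihydroxydaucan-6α-yl 4-hydroxybenzoate (CNP0290052.1)
Conditions: (salen)Co(OTs) (5 mol %, the matched enantiomer; salen = N,N'-bis(3,5-di-tert-butylsalicylidene)-trans-cyclohexane-1,2-diamine dianion), iPr2NEt, MeCN/t-BuOMe, rt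
Reagents that add atoms: none
Why: (salen)Co-catalysed carboxylate opening of an epoxide (SN2 with inversion), in which the bulky Lewis acid should activate only the disubstituted 6,7-oxirane (also hydrogen-bonded to the syn C4 hydroxyl) and the carboxylate, not the less acidic phenol, attacks C6 remote from the fully substituted C8, giving the 6α-ester and the 7β-alcohol while the trisubstituted 8,9-oxirane is untouched.

**Compound list**

1 | (1Z,5Z)-cycloocta-1,5-diene | C1C/C=C\CC/C=C\1 | starting material
2 | rac-endo,endo-cis-bicyclo[3.3.0]octane-2,6-diyl diacetate (racemic, 1R,2S,5R,6S enantiomer drawn) | CC(=O)O[C@H]1CC[C@H]2[C@@H](OC(C)=O)CC[C@@H]12 | intermediate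
3 | rac-endo,endo-cis-bicyclo[3.3.0]octane-2,6-diol (racemic, 1R,2S,5R,6S enantiomer drawn) | O[C@H]1CC[C@H]2[C@@H](O)CC[C@@H]12 | intermediate
4 | (1R,2S,5R,6S)-cis-bicyclo[3.3.0]octane-2,6-diol | O[C@H]1CC[C@H]2[C@@H](O)CC[C@@H]12 | intermediate
5 | (1R,5R)-cis-bicyclo[3.3.0]octane-2,6-dione | O=C1CC[C@H]2C(=O)CC[C@@H]12 | intermediate
6 | (1R,5R,6R)-6-hydroxy-6-isopropyl-cis-bicyclo[3.3.0]octan-2-one (C8 ketone, 4β-OH, 4α-isopropyl) | CC(C)[C@]1(O)CC[C@H]2C(=O)CC[C@@H]12 | intermediate
7 | C7=C8 trimethylsilyl enol ether of 6 carrying the 4β-trimethylsilyl ether | CC(C)[C@]1(O[Si](C)(C)C)CC[C@H]2C(O[Si](C)(C)C)=CC[C@@H]12 | intermediate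
8 | diquinane enone: 6-isopropyl-6-(trimethylsilyloxy)-cis-bicyclo[3.3.0]oct-3-en-2-one (C8 ketone, C6=C7) | CC(C)[C@]1(O[Si](C)(C)C)CC[C@H]2C(=O)C=C[C@@H]12 | intermediate
9 | 1-methyl diquinane enone: 8 with the angular methyl on C1 (α face, cis fusion) | CC(C)[C@]1(O[Si](C)(C)C)CC[C@@]2(C)C(=O)C=C[C@@H]12 | intermediate
10 | tertiary allylic alcohol: 9 after methyl addition to C8 (8β-OH, 8α-CH3) | CC(C)[C@]1(O[Si](C)(C)C)CC[C@@]2(C)[C@@](C)(O)C=C[C@@H]12 | intermediate
11 | epoxy diquinanol: 6β,7β-epoxide of 10 | CC(C)[C@]1(O[Si](C)(C)C)CC[C@@]2(C)[C@@](C)(O)[C@H]3O[C@H]3[C@@H]12 | intermediate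
12 | diphenyl(vinyl)sulfonium trifluoromethanesulfonate | C=C[S+](c1ccccc1)c1ccccc1.[O-]S(=O)(=O)C(F)(F)F | starting material
13 | keto sulfonium triflate: cyclopentane with C1 bearing β-CH3 and α-CH2CH2S+Ph2, C5 bearing the cis-6,7-epoxy C8 methyl ketone, 4β-OSiMe3 | CC(C)[C@]1(O[Si](C)(C)C)CC[C@](C)(CC[S+](c2ccccc2)c2ccccc2)[C@H]1[C@@H]3O[C@@H]3C(C)=O.[O-]S(=O)(=O)C(F)(F)F | intermediate
14 | sulfonium ylide: 13 after loss of a C9 proton | CC(C)[C@]1(O[Si](C)(C)C)CC[C@](C)(C[CH-][S+](c2ccccc2)c2ccccc2)[C@H]1[C@@H]3O[C@@H]3C(C)=O | intermediate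
15 | 6β,7β:8α,9α-diepoxy-4β-(trimethylsilyloxy)daucane | CC(C)[C@]1(O[Si](C)(C)C)CC[C@]2(C)C[C@@H]3O[C@]3(C)[C@H]4O[C@H]4[C@H]21 | intermediate
16 | 6β,7β:8α,9α-diepoxydaucan-4β-ol | CC(C)[C@]1(O)CC[C@]2(C)C[C@@H]3O[C@]3(C)[C@H]4O[C@H]4[C@H]21 | intermediate
17 | 4-hydroxybenzoic acid | OC(=O)c1ccc(O)cc1 | starting material
18 | 8α,9α-epoxy-4β,7β-dihydroxydaucan-6α-yl 4-hydroxybenzoate (CNP0290052.1) | CC(C)[C@]1(O)CC[C@]2(C)C[C@@H]3O[C@]3(C)[C@@H](O)[C@H](OC(=O)c3ccc(O)cc3)[C@H]21 | target

**Step count and risks**

Total steps: 13. Longest linear sequence: 13 steps (1 to 18).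

Steps most likely to fail:

Step 11 (proposed new method). The α-sulfonium radical may not be reduced to the ylide efficiently (back electron transfer, quenching of the excited catalyst by diphenyl sulfide), or the acceptor may add to the C1 radical without facial control. The fallback uses known chemistry only, sets out from 11 and comes back at 15. Hypoiodite β-fragmentation of 11 (PhI(OAc)2, I2, hν, CH2Cl2) gives the ring-opened tertiary iodide F1. Keck allylation (allylSnBu3, AIBN, benzene, 80 °C), anti to the C5 side chain, gives the allyl ketone F2. Wittig methylenation (Ph3P=CH2, THF) gives the diene F3. Ring-closing metathesis with the second-generation Grubbs catalyst (CH2Cl2, 40 °C) closes the seven-membered ring as the 8,9-alkene F4. Epoxidation with mCPBA/NaHCO3 anti to the 6,7-oxirane then returns to 15.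

Step 13. The carboxylate may attack C9 of the 8,9-oxirane or C7, or the phenol may compete as nucleophile; the ligand antipode that favours C6 over C7 attack is the one used. The fallback installs the ester while only one oxirane is present; it sets out from 11 and comes back at 18. Titanium-mediated C3-selective opening of the 2,3-epoxy alcohol (Ti(OiPr)4, 4-(tert-butyldimethylsilyloxy)benzoic acid, CH2Cl2) gives the diquinane diol ester F5 with inversion at C6. Silylation of the secondary 7-OH (Me3SiCl, imidazole, DMF, 0 °C) gives the silyl ether F6. Ring expansion under the conditions of step 11 gives the protected target F7, and Bu4NF/AcOH in THF removes the three silyl groups to give 18.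

Step 9. The methyl nucleophile may add from the concave face, because the convex face carries the angular methyl; the directed epoxidation of step 10 would then place the oxirane on the α face. The fallback makes the oxirane face independent of C8; it sets out from 9 and comes back at 15. The 8α-alcohol F8 from the methyl addition is treated with NBS in DMSO/H2O, where bromonium formation on the convex α face and anti attack of water at C6 give the bromohydrin F9. K2CO3 in MeOH closes the 6β,7β-oxirane by intramolecular displacement to give the C8 epimer of 11, F10. F10 is submitted to step 11 unchanged, since C8 becomes sp2 there, and returns at 15.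

Further compounds
F1 | step 11 | ring-opened tertiary iodide (iodine on C1, mixture at C1; C5 bearing the cis-6,7-epoxy C8 methyl ketone) | CC(C)[C@]1(O[Si](C)(C)C)CCC(C)(I)[C@H]1[C@@H]2O[C@@H]2C(C)=O
F2 | step 11 | allyl ketone (C1: β-CH3, α-allyl) | CC(C)[C@]1(O[Si](C)(C)C)CC[C@](C)(CC=C)[C@H]1[C@@H]2O[C@@H]2C(C)=O
F3 | step 11 | diene (C8 methylenated) | CC(C)[C@]1(O[Si](C)(C)C)CC[C@](C)(CC=C)[C@H]1[C@@H]2O[C@@H]2C(C)=C
F4 | step 11 | 6β,7β-epoxy-4β-(trimethylsilyloxy)dauc-8-ene | CC(C)[C@]1(O[Si](C)(C)C)CC[C@]2(C)CC=C(C)[C@H]3O[C@H]3[C@H]21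
F5 | step 13 | diquinane diol ester (6α-aroyloxy, 7β-OH, 8β-OH; aryl = 4-(tert-butyldimethylsilyloxy)phenyl) | CC(C)[C@]1(O[Si](C)(C)C)CC[C@@]2(C)[C@@](C)(O)[C@@H](O)[C@H](OC(=O)c3ccc(O[Si](C)(C)C(C)(C)C)cc3)[C@@H]12
F6 | step 13 | 7-O-trimethylsilyl ether of F5 | CC(C)[C@]1(O[Si](C)(C)C)CC[C@@]2(C)[C@@](C)(O)[C@@H](O[Si](C)(C)C)[C@H](OC(=O)c3ccc(O[Si](C)(C)C(C)(C)C)cc3)[C@@H]12
F7 | step 13 | tris-silylated target (4-OSiMe3, 7-OSiMe3, aryl OSiMe2tBu) | CC(C)[C@]1(O[Si](C)(C)C)CC[C@]2(C)C[C@@H]3O[C@]3(C)[C@@H](O[Si](C)(C)C)[C@H](OC(=O)c3ccc(O[Si](C)(C)C(C)(C)C)cc3)[C@H]21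
F8 | step 9 | C8 epimer of 10 (8α-OH, 8β-CH3) | CC(C)[C@]1(O[Si](C)(C)C)CC[C@@]2(C)[C@](C)(O)C=C[C@@H]12
F9 | step 9 | bromohydrin (7α-Br, 6β-OH, 8α-OH) | CC(C)[C@]1(O[Si](C)(C)C)CC[C@@]2(C)[C@](C)(O)[C@H](Br)[C@@H](O)[C@@H]12
F10 | step 9 | C8 epimer of 11 (6β,7β-oxirane, 8α-OH) | CC(C)[C@]1(O[Si](C)(C)C)CC[C@@]2(C)[C@](C)(O)[C@H]3O[C@H]3[C@@H]12
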